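**Plan**

- Retrosynthesis first cuts the two aryl O–Si bonds, then opens ring A at C1–C2, C2–C3 and C4–C5. This gives an ester-terminated vinylketene (C2, C5, C6, C1) and a prenyl-substituted siloxyalkyne (C3, C4).
- The feature that allows this is the C2 hydroxyl of ring A, which sits between the C3 prenyl group and the C1 ester, with the second oxygen meta at C4. C2 is read as a ketene carbonyl carbon and C3/C4 as an oxygen-polarised alkyne.
- The vinylketene is masked as a dienoyl chloride. Its tetrasubstituted alkene is cut at the bond to the CH2CO2Me group (enol triflate plus zinc ester enolate) and at the prenyl bond (β-ketoester alkylation), which leads back to phloretic acid.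
- Forward: ring B is bought; its side chain is extended to a β-ketoester, prenylated, triflated, coupled, unmasked to the acid and chlorinated. The siloxyalkyne comes from 4-methylpent-3-enoic acid through an ester-to-ynolate homologation. Ring A arises last, in one operation, and fluoride then frees the phenols.
- Stereochemistry: the target has no stereocentre. The only stereo-element on the way is the Z alkene of the acid chloride arm, which comes from a chelated enolate and disappears in the benzannulation.

Key step: step 10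

Remark: ring A is numbered from the ester-bearing carbon (C1 CO2Me, C2 OH, C3 prenyl, C4 OH, C5 prenyl, C6 arylethyl); ring B is the 4-hydroxyphenyl ring. Either alkene isomer of the acid chloride should give the same vinylketene, so the Z geometry is drawn because the chosen chemistry delivers it, not because the key step requires it.

**Route**

Step 1
Reactants: 1 phloretic acid
Product: 3 3-[4-(triisopropylsilyloxy)phenyl]propanoic acid, via silyl ester 2 (not isolated)
Conditions: i-Pr3SiCl (2.2 equiv), imidazole, DMF, rt; then K2CO3, THF/MeOH/H2O, 0 °C to rt; 1 M HCl to pH 3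
Reagents that add atoms: chlorotriisopropylsilane, CC(C)[Si](Cl)(C(C)C)C(C)C
Why: Imidazole-mediated silylation of phenol and carboxyl, followed by selective hydrolysis of the much more labile silyl ester, should leave the aryl silyl ether in place.

Step 2
Reactants: 3 3-[4-(triisopropylsilyloxy)phenyl]propanoic acid
Product: 5 tert-butyl 3-oxo-5-[4-(triisopropylsilyloxy)phenyl]pentanoate, via acyl Meldrum's acid 4 (not isolated)
Conditions: Meldrum's acid, DCC, DMAP, CH2Cl2, 0 °C to rt; filter; then t-BuOH, toluene, 90 °C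
Reagents that add atoms: Meldrum's acid (2,2-dimethyl-1,3-dioxane-4,6-dione), CC1(C)OC(=O)CC(=O)O1; tert-butanol, CC(C)(C)O
Why: C-acylation of Meldrum's acid, then thermal loss of acetone to an acylketene that is trapped by tert-butanol and decarboxylates, is the standard β-ketoester synthesis.

Step 3
Reactants: 5 tert-butyl 3-oxo-5-[4-(triisopropylsilyloxy)phenyl]pentanoate; 6 prenyl bromide
Product: 7 tert-butyl 2-(3-methylbut-2-enyl)-3-oxo-5-[4-(triisopropylsilyloxy)phenyl]pentanoate (racemic)
Conditions: K2CO3, acetone, 40 °C, 1.0 equiv of 6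
Reagents that add atoms: none
Why: SN2 C-alkylation of the β-ketoester enolate with the allylic bromide; the new α-stereocentre is racemic and is erased in step 4.

Step 4
Reactants: 7 tert-butyl 2-(3-methylbut-2-enyl)-3-oxo-5-[4-(triisopropylsilyloxy)phenyl]pentanoate
Product: 9 tert-butyl (Z)-2-(3-methylbut-2-enyl)-5-[4-(triisopropylsilyloxy)phenyl]-3-(trifluoromethylsulfonyloxy)pent-2-enoate, via sodium enolate 8 (not isolated)
Conditions: NaH, Et2O, 0 °C; then Tf2O, −78 °C to 0 °C
Reagents that add atoms: trifluoromethanesulfonic anhydride, O=S(=O)(OS(=O)(=O)C(F)(F)F)C(F)(F)F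
Why: O-sulfonylation of the sodium enolate, whose chelation between the enolate oxygen and the ester carbonyl in the weakly coordinating solvent should place the triflate cis to the ester (Z).

Step 5
Reactants: 9 tert-butyl (Z)-2-(3-methylbut-2-enyl)-5-[4-(triisopropylsilyloxy)phenyl]-3-(trifluoromethylsulfonyloxy)pent-2-enoate; 10 methyl bromoacetate
Product: 12 tert-butyl (Z)-3-(2-methoxy-2-oxoethyl)-2-(3-methylbut-2-enyl)-5-[4-(triisopropylsilyloxy)phenyl]pent-2-enoate, via Reformatsky reagent 11 (not isolated)
Conditions: Zn dust, THF, 40 °C (10 to 11, 2 equiv); then 9, Pd2(dba)3, XPhos, THF, 50 °C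
Reagents that add atoms: none
Why: Negishi coupling of the activated enol triflate with the zinc ester enolate, in which oxidative addition and reductive elimination at zerovalent/divalent palladium proceed with retention, should put the CH2CO2Me group cis to the tert-butyl ester.

Step 6
Reactants: 12 tert-butyl (Z)-3-(2-methoxy-2-oxoethyl)-2-(3-methylbut-2-enyl)-5-[4-(triisopropylsilyloxy)phenyl]pent-2-enoate
Product: 14 (Z)-3-(2-methoxy-2-oxoethyl)-2-(3-methylbut-2-enyl)-5-[4-(triisopropylsilyloxy)phenyl]pent-2-enoic acid, via trimethylsilyl ester 13 (not isolated)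
Conditions: Me3SiOTf, 2,6-lutidine, CH2Cl2, 0 °C; then pH 4 aqueous buffer
Reagents that add atoms: none
Why: Non-protic tert-butyl ester cleavage (O-silylation, loss of 2-methylpropene, hydrolysis of the silyl ester on work-up) should spare the methyl ester, the aryl silyl ether and the prenyl alkene because no strong protic acid is present.

Step 7
Reactants: 14 (Z)-3-(2-methoxy-2-oxoethyl)-2-(3-methylbut-2-enyl)-5-[4-(triisopropylsilyloxy)phenyl]pent-2-enoic acid
Product: 15 methyl (Z)-4-(chlorocarbonyl)-7-methyl-3-{2-[4-(triisopropylsilyloxy)phenyl]ethyl}octa-3,6-dienoate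
Conditions: 1-chloro-N,N,2-trimethylprop-1-en-1-amine (1.0 equiv), CH2Cl2, 0 °C to rt; concentrate, use crude at once
Reagents that add atoms: 1-chloro-N,N,2-trimethylprop-1-en-1-amine, CC(C)=C(Cl)N(C)C
Why: Acid chloride formation with the α-chloroenamine is neutral and sets no HCl free, which protects the prenyl alkene and the silyl ether.

Step 8
Reactants: 16 4-methylpent-3-enoic acid
Product: 17 ethyl 4-methylpent-3-enoate
Conditions: EtI, K2CO3, DMF, rt
Reagents that add atoms: iodoethane, CCI
Why: SN2 O-alkylation of the carboxylate avoids the acid-induced lactonisation and alkene migration that a Fischer esterification of this β,γ-unsaturated acid would risk.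

Step 9
Reactants: 17 ethyl 4-methylpent-3-enoate
Product: 19 triisopropyl(5-methylhex-4-en-1-ynyloxy)silane, via lithium ynolate 18 (not isolated)
Conditions: CH2Br2, lithium 2,2,6,6-tetramethylpiperidide (from the amine and n-BuLi), THF, −78 °C; LiN(SiMe3)2; n-BuLi, −78 °C to rt; then i-Pr3SiCl, −78 °C to 0 °C
Reagents that add atoms: dibromomethane, BrCBr; chlorotriisopropylsilane, CC(C)[Si](Cl)(C(C)C)C(C)C
Why: Kowalski homologation stopped at the ynolate: the dibromomethyl carbenoid adds to the ester, the derived dibromoketone enolate undergoes bromine–lithium exchange and 1,2-shift to ynolate 18, and the bulky silyl chloride traps it on oxygen.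

Step 10
Reactants: 15 methyl (Z)-4-(chlorocarbonyl)-7-methyl-3-{2-[4-(triisopropylsilyloxy)phenyl]ethyl}octa-3,6-dienoate; 19 triisopropyl(5-methylhex-4-en-1-ynyloxy)silane
Product: 24 methyl 2-hydroxy-3,5-bis(3-methylbut-2-enyl)-4-(triisopropylsilyloxy)-6-{2-[4-(triisopropylsilyloxy)phenyl]ethyl}benzoate, via vinylketene 20 (not isolated), via vinylcyclobutenone 21 (not isolated), via dienylketene 22 (not isolated), via cyclohexadienone 23 (not isolated)
Conditions: Et3N (1.5 equiv), toluene, 0 °C to rt, 15 added slowly to 19 (1.3 equiv); filter under argon; then 90 °C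
Reagents that add atoms: none
Why: Proposed new method: Et3N removes the doubly activated hydrogen between the alkene and the methyl ester of 15 and chloride leaves (1,4-dehydrochlorination) to give vinylketene 20, whose ketene C=C adds the oxygen-polarised alkyne 19 in a (2+2) cycloaddition that joins the nucleophilic prenyl-bearing alkyne carbon to the ketene carbonyl carbon (C2–C3) and the oxygen-bearing carbon to the ketene alpha-carbon (C4–C5), closing the four-membered ring of 21. On heating, 21 should open by four-electron electrocyclic cleavage to dienylketene 22, and ring A should close by a thermal six-electron disrotatory electrocyclisation between the ketene carbon and the ester-bearing terminus (C1–C2) to dienone 23, which tautomerises to the hydrogen-bonded salicylate 24. The closest known reaction type is the Danheiser benzannulation of siloxyalkynes with vinylketenes released from cyclobutenones or diazo ketones, together with the known formation of vinylketenes from unsaturated acid chlorides and Et3N; what is new is an ester-terminated, fully substituted vinylketene from an acid chloride leading to a hexasubstituted arene. No stereocentre is created in 24, and the alkene geometry of 15 is not carried into the ketene. The step needs the regiochemistry of the (2+2) addition, which the polarisation of 19 by its oxygen secures (the oxygens end up meta at C2 and C4), and it needs deprotonation at the ester-flanked CH2 rather than at the arylethyl CH2, which the far higher acidity of the former secures; allylic strain should turn the ester of 20 away from the ketene, so that oxa-cyclisation to a pyranone is avoided and hydrogen is the inside substituent in the ring closure.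

Step 11
Reactants: 24 methyl 2-hydroxy-3,5-bis(3-methylbut-2-enyl)-4-(triisopropylsilyloxy)-6-{2-[4-(triisopropylsilyloxy)phenyl]ethyl}benzoate
Product: 25 methyl 2,4-dihydroxy-6-[2-(4-hydroxyphenyl)ethyl]-3,5-bis(3-methylbut-2-enyl)benzoate
Conditions: Bu4NF, AcOH, THF, 0 °C
Reagents that add atoms: none
Why: Fluoride should cleave both aryl silyl ethers, and the acetic acid buffer keeps the phenols protonated so that the electron-rich resorcinol ring and the hindered, hydrogen-bonded methyl ester are left alone.

**Compound list**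

1 | phloretic acid, 3-(4-hydroxyphenyl)propanoic acid | OC(=O)CCc1ccc(O)cc1 | starting material
2 | triisopropylsilyl 3-[4-(triisopropylsilyloxy)phenyl]propanoate | CC(C)[Si](OC(=O)CCc1ccc(O[Si](C(C)C)(C(C)C)C(C)C)cc1)(C(C)C)C(C)C | intermediate
3 | 3-[4-(triisopropylsilyloxy)phenyl]propanoic acid | OC(=O)CCc1ccc(O[Si](C(C)C)(C(C)C)C(C)C)cc1 | intermediate
4 | 2,2-dimethyl-5-{3-[4-(triisopropylsilyloxy)phenyl]propanoyl}-1,3-dioxane-4,6-dione | CC1(C)OC(=O)C(C(=O)CCc2ccc(O[Si](C(C)C)(C(C)C)C(C)C)cc2)C(=O)O1 | intermediate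
5 | tert-butyl 3-oxo-5-[4-(triisopropylsilyloxy)phenyl]pentanoate | CC(C)(C)OC(=O)CC(=O)CCc1ccc(O[Si](C(C)C)(C(C)C)C(C)C)cc1 | intermediate
6 | prenyl bromide, 1-bromo-3-methylbut-2-ene | CC(C)=CCBr | starting material
7 | tert-butyl 2-(3-methylbut-2-enyl)-3-oxo-5-[4-(triisopropylsilyloxy)phenyl]pentanoate (racemic) | CC(C)(C)OC(=O)C(CC=C(C)C)C(=O)CCc1ccc(O[Si](C(C)C)(C(C)C)C(C)C)cc1 | intermediate
8 | sodium (Z)-1-tert-butoxy-2-(3-methylbut-2-enyl)-1-oxo-5-[4-(triisopropylsilyloxy)phenyl]pent-2-en-3-olate | [Na+].CC(C)(C)OC(=O)/C(CC=C(C)C)=C(\[O-])CCc1ccc(O[Si](C(C)C)(C(C)C)C(C)C)cc1 | intermediate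
9 | tert-butyl (Z)-2-(3-methylbut-2-enyl)-5-[4-(triisopropylsilyloxy)phenyl]-3-(trifluoromethylsulfonyloxy)pent-2-enoate | CC(C)(C)OC(=O)/C(CC=C(C)C)=C(\OS(=O)(=O)C(F)(F)F)CCc1ccc(O[Si](C(C)C)(C(C)C)C(C)C)cc1 | intermediate
10 | methyl bromoacetate | COC(=O)CBr | starting material
11 | bromo(2-methoxy-2-oxoethyl)zinc | COC(=O)C[Zn]Br | intermediate
12 | tert-butyl (Z)-3-(2-methoxy-2-oxoethyl)-2-(3-methylbut-2-enyl)-5-[4-(triisopropylsilyloxy)phenyl]pent-2-enoate | COC(=O)C/C(CCc1ccc(O[Si](C(C)C)(C(C)C)C(C)C)cc1)=C(\C(=O)OC(C)(C)C)CC=C(C)C | intermediate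
13 | trimethylsilyl (Z)-3-(2-methoxy-2-oxoethyl)-2-(3-methylbut-2-enyl)-5-[4-(triisopropylsilyloxy)phenyl]pent-2-enoate | COC(=O)C/C(CCc1ccc(O[Si](C(C)C)(C(C)C)C(C)C)cc1)=C(\C(=O)O[Si](C)(C)C)CC=C(C)C | intermediate
14 | (Z)-3-(2-methoxy-2-oxoethyl)-2-(3-methylbut-2-enyl)-5-[4-(triisopropylsilyloxy)phenyl]pent-2-enoic acid | COC(=O)C/C(CCc1ccc(O[Si](C(C)C)(C(C)C)C(C)C)cc1)=C(\C(=O)O)CC=C(C)C | intermediate
15 | methyl (Z)-4-(chlorocarbonyl)-7-methyl-3-{2-[4-(triisopropylsilyloxy)phenyl]ethyl}octa-3,6-dienoate | COC(=O)C/C(CCc1ccc(O[Si](C(C)C)(C(C)C)C(C)C)cc1)=C(\C(=O)Cl)CC=C(C)C | intermediate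
16 | 4-methylpent-3-enoic acid | CC(C)=CCC(=O)O | starting material
17 | ethyl 4-methylpent-3-enoate | CCOC(=O)CC=C(C)C | intermediate
18 | lithium 5-methylhex-4-en-1-yn-1-olate | [Li+].[O-]C#CCC=C(C)C | intermediate
19 | triisopropyl(5-methylhex-4-en-1-ynyloxy)silane | CC(C)=CCC#CO[Si](C(C)C)(C(C)C)C(C)C | intermediate
20 | methyl (E)-7-methyl-4-(oxomethylidene)-3-{2-[4-(triisopropylsilyloxy)phenyl]ethyl}octa-2,6-dienoate | COC(=O)/C=C(\CCc1ccc(O[Si](C(C)C)(C(C)C)C(C)C)cc1)C(CC=C(C)C)=C=O | intermediate
21 | methyl (E)-3-[1,3-bis(3-methylbut-2-enyl)-4-oxo-2-(triisopropylsilyloxy)cyclobut-2-en-1-yl]-5-[4-(triisopropylsilyloxy)phenyl]pent-2-enoate (racemic) | COC(=O)/C=C(\CCc1ccc(O[Si](C(C)C)(C(C)C)C(C)C)cc1)C1(CC=C(C)C)C(=O)C(CC=C(C)C)=C1O[Si](C(C)C)(C(C)C)C(C)C | intermediate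
22 | methyl (2E,4E)-9-methyl-4-(3-methylbut-2-enyl)-6-(oxomethylidene)-5-(triisopropylsilyloxy)-3-{2-[4-(triisopropylsilyloxy)phenyl]ethyl}deca-2,4,8-trienoate | O=C=C(CC=C(C)C)/C(O[Si](C(C)C)(C(C)C)C(C)C)=C(CC=C(C)C)\C(CCc1ccc(O[Si](C(C)C)(C(C)C)C(C)C)cc1)=C\C(=O)OC | intermediate
23 | methyl 3,5-bis(3-methylbut-2-enyl)-2-oxo-4-(triisopropylsilyloxy)-6-{2-[4-(triisopropylsilyloxy)phenyl]ethyl}cyclohexa-3,5-diene-1-carboxylate (racemic) | COC(=O)C1C(=O)C(CC=C(C)C)=C(O[Si](C(C)C)(C(C)C)C(C)C)C(CC=C(C)C)=C1CCc1ccc(O[Si](C(C)C)(C(C)C)C(C)C)cc1 | intermediate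
24 | methyl 2-hydroxy-3,5-bis(3-methylbut-2-enyl)-4-(triisopropylsilyloxy)-6-{2-[4-(triisopropylsilyloxy)phenyl]ethyl}benzoate | COC(=O)c1c(O)c(CC=C(C)C)c(O[Si](C(C)C)(C(C)C)C(C)C)c(CC=C(C)C)c1CCc1ccc(O[Si](C(C)C)(C(C)C)C(C)C)cc1 | intermediate
25 | methyl 2,4-dihydroxy-6-[2-(4-hydroxyphenyl)ethyl]-3,5-bis(3-methylbut-2-enyl)benzoate | COC(=O)c1c(O)c(CC=C(C)C)c(O)c(CC=C(C)C)c1CCc1ccc(O)cc1 | target

**Step count**

Total: 11 steps. Longest linear sequence: 9 steps (steps 1 to 7, then 10 and 11); the siloxyalkyne arm (steps 8 and 9) joins at step 10.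

**Steps most likely to fail**

Step 10 (the proposed method). The crowded vinylketene may dimerise, or cyclise through its own ester carbonyl, before the alkyne intercepts it. The ammonium salt may also protonate the siloxyalkyne, or the (2+2) adduct may not open and re-close, so that no arene forms. The fallback uses known chemistry and leaves the benzannulation aside; it sets out from acid 3 and prenyl bromide 6 and comes back to the route at target 25. Acid 3 is activated with 1,1'-carbonyldiimidazole to 1-{3-[4-(triisopropylsilyloxy)phenyl]propanoyl}imidazole F1. F1 acylates the terminal carbon of the trianion of purchased methyl 3,5-dioxohexanoate (LiN(i-Pr)2, THF, −78 °C) to give methyl 3,5,7-trioxo-9-[4-(triisopropylsilyloxy)phenyl]nonanoate F2. Under mild base (Et3N, CH2Cl2, then dilute acid) this polyketide chain should undergo intramolecular aldol condensation between its C2 and C7 and dehydrate to methyl 2,4-dihydroxy-6-{2-[4-(triisopropylsilyloxy)phenyl]ethyl}benzoate F3. The two free ring positions, both ortho to the C4 oxygen, are then C-prenylated with 6 through the sodium phenoxide in toluene (NaH, excess 6) to give methyl 2,4-dihydroxy-3,5-bis(3-methylbut-2-enyl)-6-{2-[4-(triisopropylsilyloxy)phenyl]ethyl}benzoate F4. Bu4NF, as in step 11, then gives 25.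

Step 5. Oxidative addition and transmetalation at the tetrasubstituted triflate may be slow, and proton transfer from the acidic CH2 of the product to the zinc enolate may stall the coupling and let the alkene lose its position or geometry. The fallback replaces the cross-coupling by an addition–elimination and a decarboxylation; it sets out from enol triflate 9 and comes back at acid 14. Sodium tert-butyl methyl malonate (from the malonate and NaH, THF/DMF) displaces the triflate of 9 by conjugate addition–elimination to give di-tert-butyl (Z)-2-(methoxycarbonyl)-4-(3-methylbut-2-enyl)-3-{2-[4-(triisopropylsilyloxy)phenyl]ethyl}pent-3-enedioate F5. Me3SiOTf and 2,6-lutidine, as in step 6, convert both tert-butyl esters into bis(trimethylsilyl) (Z)-2-(methoxycarbonyl)-4-(3-methylbut-2-enyl)-3-{2-[4-(triisopropylsilyloxy)phenyl]ethyl}pent-3-enedioate F6. Aqueous work-up gives the malonic half-acid (Z)-2-(methoxycarbonyl)-4-(3-methylbut-2-enyl)-3-{2-[4-(triisopropylsilyloxy)phenyl]ethyl}pent-3-enedioic acid F7, and gentle warming should expel CO2 to leave 14.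

Step 9. Deprotonation of the β,γ-unsaturated ester at its doubly activated α-position may compete with carbonyl addition of the carbenoid, and the skipped ene-yne position may isomerise under the excess base. The fallback makes the ynolate by oxidation of an acetylide instead of by rearrangement; it sets out from prenyl bromide 6 and comes back at ynolate 18, and so at 19. Bromide 6 is coupled with ethynylmagnesium bromide under CuBr·SMe2 catalysis (THF, 0 °C) to give 5-methylhex-4-en-1-yne F8. n-BuLi (THF, −78 °C) gives lithium 5-methylhex-4-en-1-ynide F9, which lithium tert-butyl peroxide (from t-BuOOH and LiN(SiMe3)2) should oxidise to 18; silylation as in step 9 gives 19.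

**Further compounds**

F1 | step 10 | 1-{3-[4-(triisopropylsilyloxy)phenyl]propanoyl}imidazole | O=C(CCc1ccc(O[Si](C(C)C)(C(C)C)C(C)C)cc1)n1ccnc1
F2 | step 10 | methyl 3,5,7-trioxo-9-[4-(triisopropylsilyloxy)phenyl]nonanoate | COC(=O)CC(=O)CC(=O)CC(=O)CCc1ccc(O[Si](C(C)C)(C(C)C)C(C)C)cc1
F3 | step 10 | methyl 2,4-dihydroxy-6-{2-[4-(triisopropylsilyloxy)phenyl]ethyl}benzoate | COC(=O)c1c(O)cc(O)cc1CCc1ccc(O[Si](C(C)C)(C(C)C)C(C)C)cc1
F4 | step 10 | methyl 2,4-dihydroxy-3,5-bis(3-methylbut-2-enyl)-6-{2-[4-(triisopropylsilyloxy)phenyl]ethyl}benzoate | COC(=O)c1c(O)c(CC=C(C)C)c(O)c(CC=C(C)C)c1CCc1ccc(O[Si](C(C)C)(C(C)C)C(C)C)cc1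
F5 | step 5 | di-tert-butyl (Z)-2-(methoxycarbonyl)-4-(3-methylbut-2-enyl)-3-{2-[4-(triisopropylsilyloxy)phenyl]ethyl}pent-3-enedioate | COC(=O)C(C(=O)OC(C)(C)C)/C(CCc1ccc(O[Si](C(C)C)(C(C)C)C(C)C)cc1)=C(\C(=O)OC(C)(C)C)CC=C(C)C
F6 | step 5 | bis(trimethylsilyl) (Z)-2-(methoxycarbonyl)-4-(3-methylbut-2-enyl)-3-{2-[4-(triisopropylsilyloxy)phenyl]ethyl}pent-3-enedioate | COC(=O)C(C(=O)O[Si](C)(C)C)/C(CCc1ccc(O[Si](C(C)C)(C(C)C)C(C)C)cc1)=C(\C(=O)O[Si](C)(C)C)CC=C(C)C
F7 | step 5 | (Z)-2-(methoxycarbonyl)-4-(3-methylbut-2-enyl)-3-{2-[4-(triisopropylsilyloxy)phenyl]ethyl}pent-3-enedioic acid | COC(=O)C(C(=O)O)/C(CCc1ccc(O[Si](C(C)C)(C(C)C)C(C)C)cc1)=C(\C(=O)O)CC=C(C)C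
F8 | step 9 | 5-methylhex-4-en-1-yne | C#CCC=C(C)C
F9 | step 9 | lithium 5-methylhex-4-en-1-ynide | [Li+].[C-]#CCC=C(C)C
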